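## Retrosynthetic overview

- Lactone atoms: O1, C2 (C=O), C3 (carbinol), C4 (CH bearing the aroyl group), C5 (OCH2). The only ring of the target is closed last, by making the C4–C5 bond.
- Enabling feature: C4 is the α-carbon of the exocyclic aryl ketone. The chain C4–C3–C2(=O)–O1 holds a CH2Cl group parked on O1 within 5-exo-tet reach of that enolate carbon. An acyclic keto ester with one stereocentre (C3) therefore becomes the lactone, and C3 sets C4.
- The C3 oxygen is silylated for this step, because a free alkoxide would cleave C3–C4 (retro-aldol) or attack the CH2Cl group.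
- C2, C3, C4 and the ketone carbon are the four carbons of L-malic acid. C3 becomes quaternary by benzylation of the pivalaldehyde acetal (temporary 1,3-dioxolan-4-one ring). The aryl ketone comes from a Negishi acylation.
- Ring order: temporary dioxolanone (made in step 1, removed in step 5), then the γ-lactone (step 8). Both phenols travel as benzyl ethers and are freed last.

Key step: step 8

Remark: compounds 1, 2, 4 and 8 are taken as commercial, and the C4 epimer with the aroyl group trans to the benzyl group is taken as the more stable one.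

## Route

Step 1
Reactants: 1 L-malic acid; 2 pivalaldehyde
Product: 3 (2S,4S)-2-tert-butyl-5-oxo-1,3-dioxolane-4-acetic acid (cis acetal)
Conditions: p-TsOH·H2O (cat.), H2SO4 (cat.), pentane, reflux, Dean–Stark trap; recrystallisation
Reagents that add atoms: none
Why: Acid-catalysed acetalisation with azeotropic removal of water should engage the α-hydroxy acid unit as the five-membered dioxolanone rather than the six-membered alternative, and the new acetal centre equilibrates to the cis (2S) isomer, which can be purified by crystallisation.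

Step 2
Reactants: 4 4-(benzyloxy)-3-methoxybenzyl alcohol
Product: 5 4-(benzyloxy)-3-methoxybenzyl bromide
Conditions: PBr3, Et2O, 0 °C
Reagents that add atoms: phosphorus tribromide, BrP(Br)Br
Why: This is the standard conversion of an electron-rich benzylic alcohol into the bromide (SN2 on the phosphite ester), and no stereocentre is involved.

Step 3
Reactants: 3 dioxolanone acid; 5 benzyl bromide
Product: 7 (2S,4S)-4-[4-(benzyloxy)-3-methoxybenzyl]-2-tert-butyl-5-oxo-1,3-dioxolane-4-acetic acid, via dilithio enolate carboxylate 6 (not isolated)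
Conditions: LiN(SiMe3)2 (2.1 equiv), THF, −78 °C; then 5, −78 → −20 °C; 1 M HCl
Reagents that add atoms: none
Why: This is an enolate alkylation by self-regeneration of the stereocentre, in which the ring carbon is planar in 6 and the tert-butyl group shields one face, so the bromide should enter trans to it, replace H with retention and set the quaternary (S) carbinol carbon.

Step 4
Reactants: 7 benzylated dioxolanone acid; 8 1-(benzyloxy)-4-bromo-2-methoxybenzene
Product: 11 (2S,5S)-5-[4-(benzyloxy)-3-methoxybenzyl]-5-{2-[4-(benzyloxy)-3-methoxyphenyl]-2-oxoethyl}-2-tert-butyl-1,3-dioxolan-4-one, via acid chloride 9 (not isolated), via arylzinc chloride 10 (not isolated)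
Conditions: 7, (COCl)2, DMF (cat.), CH2Cl2, 0 → 25 °C, evaporate; 8, Mg turnings, LiCl, ZnCl2, THF, 25 °C; combine, Pd(PPh3)4 (3 mol %), THF, 0 → 25 °C
Reagents that add atoms: none
Why: In this Negishi acylation the acid chloride should couple with the arylzinc chloride under zerovalent palladium catalysis much faster than the organozinc can touch the dioxolanone, and no stereocentre is affected.

Step 5
Reactants: 11 dioxolanone ketone
Product: 12 (2S)-2-[4-(benzyloxy)-3-methoxybenzyl]-4-[4-(benzyloxy)-3-methoxyphenyl]-2-hydroxy-4-oxobutanoic acid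
Conditions: LiOH, THF/H2O, 0 °C, 30 min; 1 M HCl to pH 3
Reagents that add atoms: water, O
Why: The dioxolanone is an activated acylal-type ester, so hydroxide should cleave the acyl–oxygen bond at 0 °C and the remaining hemiacetal loses pivalaldehyde, while the short cold exposure should spare the β-hydroxy ketone and the quaternary centre cannot epimerise.

Step 6
Reactants: 12 hydroxy keto acid
Product: 13 chloromethyl (2S)-2-[4-(benzyloxy)-3-methoxybenzyl]-4-[4-(benzyloxy)-3-methoxyphenyl]-2-hydroxy-4-oxobutanoate
Conditions: ClCH2OSO2Cl, NaHCO3, Bu4NHSO4 (cat.), CH2Cl2/H2O, 0 → 25 °C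
Reagents that add atoms: chloromethyl chlorosulfate, ClCOS(=O)(=O)Cl
Why: Phase-transfer O-alkylation of the carboxylate, with chlorosulfate as the leaving group, is the standard route to chloromethyl esters, and the weak base should leave the tertiary alcohol and the ketone untouched.

Step 7
Reactants: 13 chloromethyl ester
Product: 14 chloromethyl (2S)-2-[4-(benzyloxy)-3-methoxybenzyl]-4-[4-(benzyloxy)-3-methoxyphenyl]-4-oxo-2-(trimethylsilyloxy)butanoate
Conditions: Me3SiOTf, 2,6-lutidine, CH2Cl2, −78 → 0 °C
Reagents that add atoms: trimethylsilyl trifluoromethanesulfonate, C[Si](C)(C)OS(=O)(=O)C(F)(F)F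
Why: A silyl triflate with a hindered pyridine base silylates hindered tertiary alcohols, and the base is too weak to enolise the aryl ketone.

Step 8
Reactants: 14 silylated chloromethyl ester
Product: 17 (3S,4S)-4-[4-(benzyloxy)-3-methoxybenzoyl]-3-[4-(benzyloxy)-3-methoxybenzyl]-3-hydroxydihydrofuran-2(3H)-one, via lithium enolate 15 (not isolated), via silyl ether lactone 16 (not isolated)
Conditions: LiN(SiMe3)2 (1.1 equiv), THF (0.01 M), −78 → −30 °C; then 1 M HCl, THF, 0 °C
Reagents that add atoms: none
Why: LiN(SiMe3)2 removes a C4 proton (the only acidic C–H, α to the aryl ketone) to give the (Z)-lithium enolate 15, whose carbon displaces chloride from the CH2Cl group held on the carboxyl oxygen, and the acidic work-up then removes the Me3Si group. The closest known reaction type is the intramolecular SN2 alkylation of a ketone enolate, here with an acyloxymethyl halide (the electrophile class of pivaloyloxymethyl halides) as the alkylating carbon. The lactone ring O1–C2–C3–C4–C5 closes in the 5-(enolexo)-exo-tet mode, with the enolate double bond and the leaving group both outside the forming ring. The new C4 stereocentre is controlled by C3: allylic 1,3-strain and lithium bridging place the C3–OSiMe3 bond in the enolate plane next to the enolate oxygen, the ester arm reaches one face and the benzyl group covers the other, so the aroyl group should end cis to the oxygen and trans to the benzyl group (4S), which is also the more stable epimer at this enolisable centre. The step needs C- over O-alkylation, no retro-aldol cleavage and no attack of the carbinol oxygen on CH2Cl: O-alkylation would require a seven-membered ring, and the silyl ether removes the alkoxide that would trigger the other two. Low temperature and high dilution should hold back loss of silanolate from the enolate and intermolecular alkylation.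

Step 9
Reactants: 17 dibenzyl ether lactone
Product: 18 (3S,4S)-3-hydroxy-4-(4-hydroxy-3-methoxybenzoyl)-3-(4-hydroxy-3-methoxybenzyl)dihydrofuran-2(3H)-one (target)
Conditions: H2 (1 atm), Pd/C, EtOAc, 25 °C, stopped at full debenzylation
Reagents that add atoms: none
Why: Hydrogenolysis of the two aryl benzyl ethers should be faster than reduction of the electron-rich aryl ketone, and the neutral medium avoids retro-aldol cleavage and epimerisation at C4.

## Compound list

1 | L-malic acid | OC(=O)C[C@H](O)C(=O)O | starting material
2 | pivalaldehyde | CC(C)(C)C=O | starting material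
3 | (2S,4S)-2-tert-butyl-5-oxo-1,3-dioxolane-4-acetic acid | CC(C)(C)[C@H]1O[C@@H](CC(=O)O)C(=O)O1 | intermediate
4 | 4-(benzyloxy)-3-methoxybenzyl alcohol | COc1cc(CO)ccc1OCc1ccccc1 | starting material
5 | 4-(benzyloxy)-3-methoxybenzyl bromide | COc1cc(CBr)ccc1OCc1ccccc1 | intermediate
6 | dilithio enolate carboxylate of 3 | CC(C)(C)[C@H]1OC(CC(=O)O[Li])=C(O[Li])O1 | intermediate
7 | (2S,4S)-4-[4-(benzyloxy)-3-methoxybenzyl]-2-tert-butyl-5-oxo-1,3-dioxolane-4-acetic acid | CC(C)(C)[C@H]1O[C@](CC(=O)O)(Cc2ccc(OCc3ccccc3)c(OC)c2)C(=O)O1 | intermediate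
8 | 1-(benzyloxy)-4-bromo-2-methoxybenzene | COc1cc(Br)ccc1OCc1ccccc1 | starting material
9 | acid chloride of 7 | CC(C)(C)[C@H]1O[C@](CC(=O)Cl)(Cc2ccc(OCc3ccccc3)c(OC)c2)C(=O)O1 | intermediate
10 | [4-(benzyloxy)-3-methoxyphenyl]zinc chloride | COc1cc([Zn]Cl)ccc1OCc1ccccc1 | intermediate
11 | (2S,5S)-5-[4-(benzyloxy)-3-methoxybenzyl]-5-{2-[4-(benzyloxy)-3-methoxyphenyl]-2-oxoethyl}-2-tert-butyl-1,3-dioxolan-4-one | CC(C)(C)[C@H]1O[C@](CC(=O)c2ccc(OCc3ccccc3)c(OC)c2)(Cc2ccc(OCc3ccccc3)c(OC)c2)C(=O)O1 | intermediate
12 | (2S)-2-[4-(benzyloxy)-3-methoxybenzyl]-4-[4-(benzyloxy)-3-methoxyphenyl]-2-hydroxy-4-oxobutanoic acid | O[C@](CC(=O)c1ccc(OCc2ccccc2)c(OC)c1)(Cc1ccc(OCc2ccccc2)c(OC)c1)C(=O)O | intermediate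
13 | chloromethyl ester of 12 | O[C@](CC(=O)c1ccc(OCc2ccccc2)c(OC)c1)(Cc1ccc(OCc2ccccc2)c(OC)c1)C(=O)OCCl | intermediate
14 | O-trimethylsilyl ether of 13 | C[Si](C)(C)O[C@](CC(=O)c1ccc(OCc2ccccc2)c(OC)c1)(Cc1ccc(OCc2ccccc2)c(OC)c1)C(=O)OCCl | intermediate
15 | (Z)-lithium enolate of 14 | C[Si](C)(C)O[C@](/C=C(\O[Li])c1ccc(OCc2ccccc2)c(OC)c1)(Cc1ccc(OCc2ccccc2)c(OC)c1)C(=O)OCCl | intermediate
16 | (3S,4S)-4-[4-(benzyloxy)-3-methoxybenzoyl]-3-[4-(benzyloxy)-3-methoxybenzyl]-3-(trimethylsilyloxy)dihydrofuran-2(3H)-one | COc1cc(C[C@@]2(O[Si](C)(C)C)C(=O)OC[C@@H]2C(=O)c2ccc(OCc3ccccc3)c(OC)c2)ccc1OCc1ccccc1 | intermediate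
17 | (3S,4S)-4-[4-(benzyloxy)-3-methoxybenzoyl]-3-[4-(benzyloxy)-3-methoxybenzyl]-3-hydroxydihydrofuran-2(3H)-one | COc1cc(C[C@@]2(O)C(=O)OC[C@@H]2C(=O)c2ccc(OCc3ccccc3)c(OC)c2)ccc1OCc1ccccc1 | intermediate
18 | (3S,4S)-3-hydroxy-4-(4-hydroxy-3-methoxybenzoyl)-3-(4-hydroxy-3-methoxybenzyl)dihydrofuran-2(3H)-one | COc1cc(C[C@@]2(O)C(=O)OC[C@@H]2C(=O)c2ccc(O)c(OC)c2)ccc1O | target

## Step count and risks

Total step count: 9. Longest linear sequence: 8 steps (steps 1 and 3 to 9, from L-malic acid).

**Step 8.** Three processes may intervene: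
- The enolate may lose silanolate by β-elimination.
- The enolate oxygen may be acylated by the activated ester, with loss of formaldehyde and chloride.
- Displacement of chloride may be too slow at the temperatures the enolate tolerates.

The fallback closes the same bond by a radical instead of an anionic path. It sets out from 14 and returns at 17. Finkelstein exchange (NaI, acetone, 25 °C) should give the iodomethyl ester F1. Me3SiOTf and Et3N in CH2Cl2 should then convert the ketone into the (Z)-trimethylsilyl enol ether F2. Irradiation with blue light in MeCN in the presence of Ir(ppy)3 and 2,6-lutidine should reduce the C–I bond. The acyloxymethyl radical should add 5-exo-trig to the enol ether carbon, and the benzylic α-silyloxy radical should be oxidised by the oxidised photocatalyst and lose its silyl group. 1 M HCl in THF then frees the carbinol to give 17.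

**Step 4.** The acid chloride may form a ketene or open the acetal by β-elimination. It may also acylate the electron-rich benzyl ring under ZnCl2 before the cross-coupling takes place. The fallback avoids the acid chloride and the organozinc. It sets out from 7 and returns at 11. EtSH, EDC·HCl and DMAP (cat.) in CH2Cl2 should give the S-ethyl thioester F3. A Liebeskind–Srogl coupling then delivers 11 under neutral conditions. It uses commercial [4-(benzyloxy)-3-methoxyphenyl]boronic acid, Pd2(dba)3, P(2-furyl)3 and copper thiophene-2-carboxylate Cu(O2CC4H3S) in THF at 50 °C.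

**Step 5.** Hydroxide may trigger retro-aldol cleavage or dehydration of the β-hydroxy ketone during removal of the acetal. The fallback avoids hydroxide altogether. It sets out from 11 and returns at 12. Acid-catalysed alcoholysis (allyl alcohol, camphorsulfonic acid cat., 60 °C) should give the allyl ester F4. Neutral deallylation with Pd(PPh3)4 and morpholine in THF at 25 °C then releases 12.

## Further compounds

F1 | step 8 | iodomethyl (2S)-2-[4-(benzyloxy)-3-methoxybenzyl]-4-[4-(benzyloxy)-3-methoxyphenyl]-4-oxo-2-(trimethylsilyloxy)butanoate | C[Si](C)(C)O[C@](CC(=O)c1ccc(OCc2ccccc2)c(OC)c1)(Cc1ccc(OCc2ccccc2)c(OC)c1)C(=O)OCI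
F2 | step 8 | (Z)-trimethylsilyl enol ether of F1 | C[Si](C)(C)O[C@](/C=C(\O[Si](C)(C)C)c1ccc(OCc2ccccc2)c(OC)c1)(Cc1ccc(OCc2ccccc2)c(OC)c1)C(=O)OCI
F3 | step 4 | S-ethyl thioester of 7 | CC(C)(C)[C@H]1O[C@](CC(=O)SCC)(Cc2ccc(OCc3ccccc3)c(OC)c2)C(=O)O1
F4 | step 5 | allyl ester of 12 | O[C@](CC(=O)c1ccc(OCc2ccccc2)c(OC)c1)(Cc1ccc(OCc2ccccc2)c(OC)c1)C(=O)OCC=C
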